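## Structural features

The target is a bicyclic diterpenoid of the ent-halimane type: a cyclohexene ring A (C1–C5 and C10, with the trisubstituted C1=C10 alkene) is fused through the C5–C10 bond to a saturated ring B (C5–C10). Ring A carries at C4 a quaternary centre bearing methyl C19 and carboxyl C18, directly beside the tertiary ring-fusion centre C5. Ring B carries the second vicinal pair, tertiary C8 (methyl C17) and quaternary C9 (methyl C20 and the side chain), so the four stereocentres (4S,5S,8R,9S) form two adjacent pairs separated by the sp2 carbon C10. In a flat projection H5, the carboxyl group and the C9 side chain lie on one face, and the methyl groups C17, C19 and C20 on the other. The side chain is a C11–C12 ethylene link to an E-trisubstituted C13=C14 alkene whose allylic C15 oxygen is acylated as a propanoate. Fragile points are this allylic ester (cleaved by base or hydride, ionised by strong Lewis acids and by zerovalent palladium), the E geometry at C13=C14, and the C1=C10 alkene, which acid could move into the C5=C10 position. The C18 carboxyl is neopentyl-like and too hindered to be freed from an ester while the propanoate stays in place. The real difficulty is to build two quaternary centres, each next to a tertiary one, and to relate the C4/C5 pair to the C8/C9 pair across C10. The key step uses the fact that ring A, with its C1=C10 double bond and the C4 (methyl, carbonyl)–C5 (H) pair, is the retron of a [4+2] cycloaddition between a diene C2=C1–C10=C5 (a vinyl group on C10 of ring B) and a 2-methylacrolein unit C3=C4.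

## Logic of the disconnections

16 to 15: no skeletal bond is cut; only the oxidation level of C18 is lowered. The hindered C18 carboxyl could not be released from an ester without loss of the C15 propanoate, so it is carried as the aldehyde that the cycloaddition delivers directly. This removes every protecting group from the endgame. The forward oxidation must spare two trisubstituted alkenes and the allylic ester; C4 is quaternary, so nothing can epimerise.

15 to 13 + 14: the C2–C3 and C4–C5 bonds of ring A are cut. This removes ring A, the quaternary centre C4 and the stereocentre C5 in one operation and leaves a monocyclic diene that holds only the C8/C9 pair, plus a four-carbon partner. The alkene is born at C1=C10 and needs no adjustment. The forward step must give ortho orientation (C4 to C5), the exo-formyl topology (CHO cis to H5) and bonding on the diene face anti to the C9 side chain.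

13 to 12 to 10: the C15–O acyl bond is cut and C15 is taken back to the ester oxidation level. An allylic propanoate would not survive the palladium and enolate chemistry used earlier, whereas the conjugated ester is robust and is the direct product of the olefination. One function is thereby carried unchanged through three steps. The forward steps need a 1,2-selective hydride reduction and an acylation that does not ionise the allylic position.

10 to 9 to 7: the C1–C10 bond between the vinyl group and ring B is cut, and the enol triflate is traced to the C10 ketone. A vinyl group on a carbon flanked by quaternary C9 is best introduced by cross-coupling, and enolisation of the C10 ketone can only go toward C5. The diene is thus reduced to a ketone, which is what conjugate-addition chemistry provides. The forward step must form the ring enolate without touching the γ-hydrogens of the conjugated ester.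

7 to 5 + 6: the C13=C14 double bond is cut. The E-trisubstituted conjugated ester is the olefination retron of a methyl ketone, which reduces the side chain to a 3-oxobutyl group and a two-carbon phosphonate. The forward step must select the side-chain carbonyl over the hindered ring carbonyl, favour the E isomer and avoid aldol closure of the 1,5-diketone.

5 to 3 + 4: the C9–C11 bond is cut. The 1,5-relationship of the C10 and C13 carbonyl groups is a Michael retron, and the quaternary centre C9 is created on a regiodefined enol ether. This removes the whole side chain and leaves a ring with a single stereocentre. The forward step must bond on the face of C9 anti to the C8 methyl group and must not oligomerise 4.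

3 to 1: the C8–C17 bond (and the O–Si bond) is cut. A β-methyl ketone is the conjugate-addition retron; the catalytic asymmetric version sets C8, the one centre from which all others are relayed, and leaves the enolate double bond at C9=C10 where the next bond is needed. The starting point becomes an achiral commercial enone. The forward step needs enantiofacial control on a 2-substituted enone and trapping of the enolate without equilibration.

## Other disconnections considered

Alternative 1: The cut runs through C5–C10 and C8–C9 and opens both rings. The precursor is the acyclic trienone A1, in which an E,E-diene (C5=C6–C7=C8) is tethered through C4–C3–C2–C1(=O) to an E-enone (C9=C10).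
- Forward step: Et2AlCl binds the C1 carbonyl and A1 should cyclise through a transition state with the tether carbonyl endo, giving the cis-fused decalin A2.
- In its favour: two rings, two C–C bonds and four stereocentres (C5, C8, C9, C10) arise in one step from a precursor with a single stereocentre (C4). On rings and stereocentres per step it is better than the chosen plan. The cis relationship of C17 and C20 follows from alkene geometry, which is at least as secure as the enolate-face control used in the chosen route.
- Against it here: the dienophile carbon C9 is β,β-disubstituted and must become quaternary, while the diene terminus C5 bonds next to quaternary C4, so the cycloaddition is crowded and slow. The only controller of the diene face is C4, whose methyl and ester groups differ little in size.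
- A2 also has the wrong functional pattern. The C1 ketone and C10–H must be turned into the C1=C10 alkene (enolisation toward hindered C10, then removal of oxygen), which destroys the C10 centre just made. C6=C7 must be saturated in the presence of C13=C14, the hindered C18 methyl ester cleaved and the silyl ether exchanged for the propanoate.
- Comparison: both plans are [4+2] cycloadditions. The chosen one is intermolecular, starts bonding at an unhindered CH2 terminus and places the alkene where the target has it. A1 needs its own enantioselective construction of quaternary C4 and two stereodefined olefinations, so the overall count would be clearly higher.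

Alternative 2: The cut is C9–C10. The precursor A3 is a ring A cyclohexenyl triflate (C10–OTf, C1=C10) with the C4/C5 pair in place and a C5 arm C6–C7–C8(CH3)–C9(CH3)=C11–C12–OSi.
- Forward step: zerovalent palladium, formed from Pd(OAc)2 and a chiral BINAP, adds to the C10–O bond. The vinylpalladium then inserts the C9=C11 alkene in the 6-exo sense, forming C9–C10, closing ring B and setting quaternary C9. β-Hydride elimination can only go toward C12, and hydrolysis of the resulting C11=C12–O unit gives the aldehyde A4.
- In its favour: it is a catalytic, ligand-controlled route to a quaternary centre under nearly neutral conditions. The C1=C10 alkene comes through unchanged from the triflate, which equals the chosen plan on this point. The β-elimination is regiochemically unambiguous.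
- Against it here: insertion into a trisubstituted alkene to form a quaternary centre beside tertiary C8 is slow. The ligand must cooperate with three existing centres (C4, C5, C8) in the insertion transition state. A3 requires separate construction of the C4/C5 pair and of C8, and a geometrically pure C9=C11 alkene.
- A4 lacks C13–C16, so the E-trisubstituted alkene and the C15 oxygen must still be added by reduction, activation and an sp3–sp2 coupling or an equivalent sequence. The C18 methyl ester must again be cleaved before the propanoate can be introduced.
- Comparison: the step forms one ring, one C–C bond and one stereocentre, against one ring, two bonds and two stereocentres in the chosen step. It cuts next to C9, which the chosen plan builds early by simple Michael chemistry. At least five operations would follow the key step, against a single oxidation in the chosen plan.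

Alternative 3: The cut is the C1=C10 double bond. The precursor A5 is ring B with an exocyclic methylidene at C10 and, on C5, the complete C4 quaternary centre carrying a but-3-enyl arm (C3–C2–C1=CH2).
- Forward step: the ruthenium alkylidene of the second-generation Grubbs catalyst should load on the terminal C1 vinyl group and close onto the C10 methylidene, expelling the two terminal methylene carbons as a gaseous C2 by-product and giving A6.
- In its favour: no stereocentre and no regiochemistry is at stake in the key step, so it is more predictable than the chosen cycloaddition. The catalyst tolerates the free acid and the silyl ether, so C18 needs no later change. The alkene lands unambiguously at C1=C10, equal to the chosen plan.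
- Against it here: the step only closes a ring. All four stereocentres and both quaternary carbons must already be present in A5, in particular the C4–C5 bond between a quaternary and a tertiary carbon on a crowded ring, which is the hardest bond of the molecule and is only moved to an earlier stage.
- The C10 methylidene is flanked by quaternary C9 and tertiary C5, so the metallacyclobutane leading to the trisubstituted alkene should form slowly. This leaves room for migration of the exocyclic double bond and for dimerisation through the vinyl group. Desilylation and acylation beside the free acid would remain.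
- Comparison: the chosen cycloaddition forms C4–C5 and sets both of its stereocentres in the ring-forming step itself. The metathesis is mechanistically more benign, but it simplifies the structure least, and the route to A5 would be longer than the seven steps to 13.

Key step: step 8

Assumption: the two chiral catalysts are identified by the face each must deliver (methyl to give 3R in step 1; bonding at the Re face of the α-carbon of 14 in step 8); if the named enantiomer of a catalyst delivered the other face, its mirror image would be used.

## Route

Step 1
Reactants: 1 2-methylcyclohex-2-en-1-one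
Product: 3 trimethyl{[(3R)-2,3-dimethylcyclohex-1-en-1-yl]oxy}silane, via dimethylaluminium enolate 2 (not isolated)
Conditions: Cu(OTf)2 (2 mol%), (R,S,S)-phosphoramidite from (R)-BINOL and bis[(S)-1-phenylethyl]amine (4 mol%), AlMe3 (1.4 equiv), Et2O, −30 °C; then TMSOTf (1.5 equiv), −30 → 0 °C; cold NaHCO3 work-up
Reagents that add atoms: trimethylaluminium C[Al](C)C; trimethylsilyl trifluoromethanesulfonate C[Si](C)(C)OS(=O)(=O)C(F)(F)F
Why: Copper-catalysed asymmetric conjugate addition of a methylaluminium reagent to a 2-substituted cyclic enone; the ligand-bound methylcopper species selects the enone face and sets the 3R centre (C8). O-Silylation of the regiodefined aluminium enolate fixes the double bond at C9=C10 for the next C–C bond.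

Step 2
Reactants: 3 trimethyl{[(3R)-2,3-dimethylcyclohex-1-en-1-yl]oxy}silane; 4 methyl vinyl ketone
Product: 5 (2S,3R)-2,3-dimethyl-2-(3-oxobutyl)cyclohexan-1-one
Conditions: 4 (1.5 equiv), BF3·OEt2 (1.1 equiv), i-PrOH (1.1 equiv), CH2Cl2, −78 °C; aq. NaHCO3
Reagents that add atoms: none
Why: Mukaiyama–Michael addition of a tetrasubstituted silyl enol ether to the BF3-activated enone; the alcohol protonates the intermediate and takes up the silyl group, which limits oligomerisation of 4. The C8 methyl group sits pseudoaxial to avoid A(1,2) strain with the C9 methyl, so the acceptor bonds to C9 on the opposite face and the chain ends trans to C17 (C17 and C20 cis).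

Step 3
Reactants: 5 (2S,3R)-2,3-dimethyl-2-(3-oxobutyl)cyclohexan-1-one; 6 triethyl phosphonoacetate
Product: 7 ethyl (2E)-5-[(1S,2R)-1,2-dimethyl-6-oxocyclohexyl]-3-methylpent-2-enoate
Conditions: 6 (1.2 equiv), NaH (1.15 equiv), THF, 0 °C; then 5, 0 → 40 °C; minor Z isomer removed by chromatography
Reagents that add atoms: none
Why: Horner–Wadsworth–Emmons olefination; the unhindered methyl ketone reacts while the ring carbonyl, flanked by quaternary C9, should not. The E isomer is favoured because the chain and the ester group avoid each other in the elimination; using no excess base limits enolisation of the diketone.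

Step 4
Reactants: 7 ethyl (2E)-5-[(1S,2R)-1,2-dimethyl-6-oxocyclohexyl]-3-methylpent-2-enoate
Product: 9 ethyl (2E)-5-[(1S,6R)-1,6-dimethyl-2-(trifluoromethanesulfonyloxy)cyclohex-2-en-1-yl]-3-methylpent-2-enoate, via potassium enolate 8 (not isolated)
Conditions: KN(SiMe3)2 (1.05 equiv), THF, −78 °C; PhNTf2 (1.1 equiv), −78 → 0 °C
Reagents that add atoms: N-phenylbis(trifluoromethanesulfonimide) O=S(=O)(N(c1ccccc1)S(=O)(=O)C(F)(F)F)C(F)(F)F
Why: Kinetic enolisation and O-triflation of a ketone; C9 is quaternary, so the enolate can only form toward C5. At −78 °C a hindered amide base removes the ketone α-hydrogen faster than a γ-hydrogen of the conjugated ester, and no stereocentre is touched.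

Step 5
Reactants: 9 ethyl (2E)-5-[(1S,6R)-1,6-dimethyl-2-(trifluoromethanesulfonyloxy)cyclohex-2-en-1-yl]-3-methylpent-2-enoate
Product: 10 ethyl (2E)-5-[(1S,6R)-2-ethenyl-1,6-dimethylcyclohex-2-en-1-yl]-3-methylpent-2-enoate
Conditions: CH2=CHSnBu3 (1.3 equiv), Pd(PPh3)4 (5 mol%), LiCl (3 equiv), THF, 65 °C
Reagents that add atoms: tributyl(ethenyl)stannane C=C[Sn](CCCC)(CCCC)CCCC
Why: Stille coupling of an enol triflate: oxidative addition of zerovalent palladium to the C10–O bond, chloride exchange, vinyl transfer from tin and reductive elimination give the 1-vinylcyclohexene. The conditions are neutral, so the conjugated ester and its geometry are untouched.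

Step 6
Reactants: 10 ethyl (2E)-5-[(1S,6R)-2-ethenyl-1,6-dimethylcyclohex-2-en-1-yl]-3-methylpent-2-enoate
Product: 12 (2E)-5-[(1S,6R)-2-ethenyl-1,6-dimethylcyclohex-2-en-1-yl]-3-methylpent-2-en-1-ol, via dienyl enal 11 (not isolated)
Conditions: i-Bu2AlH (2.5 equiv), CH2Cl2, −78 °C; aq. potassium sodium tartrate
Reagents that add atoms: none
Why: Hydride reduction of a conjugated ester by an electrophilic aluminium hydride, which attacks the carbonyl carbon only (1,2), so the C13=C14 geometry and the diene are preserved.

Step 7
Reactants: 12 (2E)-5-[(1S,6R)-2-ethenyl-1,6-dimethylcyclohex-2-en-1-yl]-3-methylpent-2-en-1-ol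
Product: 13 (2E)-5-[(1S,6R)-2-ethenyl-1,6-dimethylcyclohex-2-en-1-yl]-3-methylpent-2-en-1-yl propanoate
Conditions: (EtCO)2O (1.5 equiv), Et3N (2 equiv), DMAP (5 mol%), CH2Cl2, 0 °C
Reagents that add atoms: propanoic anhydride CCC(=O)OC(=O)CC
Why: DMAP-catalysed acyl transfer to a primary allylic alcohol under basic conditions that cannot ionise the allylic position or isomerise the acid-sensitive diene.

Step 8
Reactants: 13 (2E)-5-[(1S,6R)-2-ethenyl-1,6-dimethylcyclohex-2-en-1-yl]-3-methylpent-2-en-1-yl propanoate; 14 methacrolein
Product: 15 (1S,5S,6R,8aS)-1,5,6-trimethyl-5-[(3E)-3-methyl-5-(propanoyloxy)pent-3-en-1-yl]-1,2,3,5,6,7,8,8a-octahydronaphthalene-1-carbaldehyde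
Conditions: 14 (4 equiv), (S)-3,3-diphenyl-1-(o-tolyl)tetrahydro-1H,3H-pyrrolo[1,2-c][1,3,2]oxazaborole (20 mol%), Tf2NH (18 mol%), CH2Cl2, −78 → −40 °C
Reagents that add atoms: none
Why: The N-protonated oxazaborolidine binds the formyl oxygen of 14 (s-trans enal, formyl C–H held near the ring oxygen), lowers its LUMO and screens the Si face of its α-carbon, so the s-cis diene C2=C1–C10=C5 of 13 adds in a concerted, asynchronous [4+2] in which the C2–C3 bond leads and the C4–C5 bond follows. The closest known reaction type is the oxazaborolidinium-catalysed, exo-selective Diels–Alder reaction of 2-substituted acroleins with 1-vinylcycloalkenes. Ring A is closed by an intermolecular suprafacial cycloaddition across C2 and C5, giving the six-membered carbocycle in one step with its double bond at C1=C10. C4 is set by the catalyst through the enal face it leaves open (bonding at the Re face of the α-carbon gives 4S), and C5 is set by the exo-formyl, methyl-endo transition state, which places CHO cis to H5 (5S). The step needs ortho orientation, exo-formyl topology and bonding on the diene face anti to the C9 side chain. Ortho orientation follows because C3 bonds first to the unhindered CH2 terminus C2 while the developing charge is spread over the more substituted C1–C10–C5 unit, and the exo mode follows from the α-methyl group of 14. The required diene face is the only one compatible with the catalyst-fixed enal face in the exo mode, and the two C9 substituents (CH3 and CH2) are too alike near the reacting carbons to oppose it strongly. The s-trans rotamer of the diene would press C2 against quaternary C9, so the reactive s-cis rotamer is populated; the side-chain alkene and the propanoate are expected to be spectators at this temperature.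

Step 9
Reactants: 15 (1S,5S,6R,8aS)-1,5,6-trimethyl-5-[(3E)-3-methyl-5-(propanoyloxy)pent-3-en-1-yl]-1,2,3,5,6,7,8,8a-octahydronaphthalene-1-carbaldehyde
Product: 16 (1S,5S,6R,8aS)-1,5,6-trimethyl-5-[(3E)-3-methyl-5-(propanoyloxy)pent-3-en-1-yl]-1,2,3,5,6,7,8,8a-octahydronaphthalene-1-carboxylic acid
Conditions: NaClO2 (3 equiv), NaH2PO4 (3 equiv), 2-methylbut-2-ene (10 equiv), t-BuOH/H2O, 0 °C → rt
Reagents that add atoms: sodium chlorite [Na+].[O-]Cl=O
Why: Pinnick oxidation; chlorous acid adds to the aldehyde and fragments to the acid, and the hypochlorous acid released is taken up by the sacrificial alkene before it can reach C1=C10 or C13=C14. The buffered medium leaves the propanoate intact, and C4 is quaternary, so no centre can epimerise.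

## Compound list

1 | 2-methylcyclohex-2-en-1-one | CC1=CCCCC1=O | starting material
2 | dimethylaluminium (3R)-2,3-dimethylcyclohex-1-en-1-olate | CC1=C(O[Al](C)C)CCC[C@H]1C | intermediate
3 | trimethyl{[(3R)-2,3-dimethylcyclohex-1-en-1-yl]oxy}silane | CC1=C(O[Si](C)(C)C)CCC[C@H]1C | intermediate
4 | methyl vinyl ketone (but-3-en-2-one) | CC(=O)C=C | starting material
5 | (2S,3R)-2,3-dimethyl-2-(3-oxobutyl)cyclohexan-1-one | CC(=O)CC[C@]1(C)C(=O)CCC[C@H]1C | intermediate
6 | triethyl phosphonoacetate | CCOC(=O)CP(=O)(OCC)OCC | starting material
7 | ethyl (2E)-5-[(1S,2R)-1,2-dimethyl-6-oxocyclohexyl]-3-methylpent-2-enoate | CCOC(=O)/C=C(\C)CC[C@]1(C)C(=O)CCC[C@H]1C | intermediate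
8 | potassium (5R,6S)-6-[(3E)-5-ethoxy-3-methyl-5-oxopent-3-en-1-yl]-5,6-dimethylcyclohex-1-en-1-olate | CCOC(=O)/C=C(\C)CC[C@]1(C)C([O-])=CCC[C@H]1C.[K+] | intermediate
9 | ethyl (2E)-5-[(1S,6R)-1,6-dimethyl-2-(trifluoromethanesulfonyloxy)cyclohex-2-en-1-yl]-3-methylpent-2-enoate | CCOC(=O)/C=C(\C)CC[C@]1(C)C(OS(=O)(=O)C(F)(F)F)=CCC[C@H]1C | intermediate
10 | ethyl (2E)-5-[(1S,6R)-2-ethenyl-1,6-dimethylcyclohex-2-en-1-yl]-3-methylpent-2-enoate | CCOC(=O)/C=C(\C)CC[C@]1(C)C(C=C)=CCC[C@H]1C | intermediate
11 | (2E)-5-[(1S,6R)-2-ethenyl-1,6-dimethylcyclohex-2-en-1-yl]-3-methylpent-2-enal | O=C/C=C(\C)CC[C@]1(C)C(C=C)=CCC[C@H]1C | intermediate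
12 | (2E)-5-[(1S,6R)-2-ethenyl-1,6-dimethylcyclohex-2-en-1-yl]-3-methylpent-2-en-1-ol | OC/C=C(\C)CC[C@]1(C)C(C=C)=CCC[C@H]1C | intermediate
13 | (2E)-5-[(1S,6R)-2-ethenyl-1,6-dimethylcyclohex-2-en-1-yl]-3-methylpent-2-en-1-yl propanoate | CCC(=O)OC/C=C(\C)CC[C@]1(C)C(C=C)=CCC[C@H]1C | intermediate
14 | methacrolein (2-methylprop-2-enal) | C=C(C)C=O | starting material
15 | (1S,5S,6R,8aS)-1,5,6-trimethyl-5-[(3E)-3-methyl-5-(propanoyloxy)pent-3-en-1-yl]-1,2,3,5,6,7,8,8a-octahydronaphthalene-1-carbaldehyde (ent-halima-1(10),13E-dien-18-al 15-propanoate) | CCC(=O)OC/C=C(\C)CC[C@]1(C)C2=CCC[C@](C)(C=O)[C@H]2CC[C@H]1C | intermediate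
16 | (1S,5S,6R,8aS)-1,5,6-trimethyl-5-[(3E)-3-methyl-5-(propanoyloxy)pent-3-en-1-yl]-1,2,3,5,6,7,8,8a-octahydronaphthalene-1-carboxylic acid (15-propanoyloxy-ent-halima-1(10),13E-dien-18-oic acid) | CCC(=O)OC/C=C(\C)CC[C@]1(C)C2=CCC[C@](C)(C(=O)O)[C@H]2CC[C@H]1C | target

## Step count and least certain steps

Total step count: 9. Longest linear sequence: 9 steps (1 to 16).

Step 8 (key step). The most likely failure is erosion of diene-face or exo selectivity. The diene is chiral, and its preferred half-chair may present the face that the catalyst-fixed enal does not want, so that the endo mode or the other enal face begins to compete. A second concern is ionisation of the allylic propanoate, or oligomerisation of the diene, by the strongly acidic boron cation. The fallback sets out from 10 and returns at 16. The cycloaddition is brought forward to the conjugated ester 10, which has no ionisable allylic ester, and run with 14 under MeAlCl2 in CH2Cl2 at −78 °C without a chiral catalyst. Because 10 is a single enantiomer, the adducts from its two faces are diastereomers, and the required ethyl ent-18-oxohalima-1(10),13E-dien-15-oate F1 would be separated by chromatography. Pinnick oxidation should give the half ester ent-halima-1(10),13E-diene-15,18-dioic acid 15-ethyl ester F2. Reduction with i-Bu2AlH (3.5 equiv, −78 °C), at which temperature the hindered aluminium carboxylate should be inert, would give 15-hydroxy-ent-halima-1(10),13E-dien-18-oic acid F3. Propionylation with propanoic anhydride and pyridine, followed by aqueous cleavage of the mixed anhydride at its unhindered carbonyl, would give 16.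

Step 3. The most likely failure is base-induced intramolecular aldol addition of the side-chain enolate to the ring carbonyl, since 5 is a 1,5-diketone and the alkoxide intermediates of the olefination are basic. Incomplete E selectivity at the new trisubstituted alkene is a second concern. The fallback sets out from 3 and returns at 10. MeLi cleaves 3 to the lithium enolate, which is alkylated with 2-(2-iodoethyl)-2-methyl-1,3-dioxolane in THF/DMPU to give (2S,3R)-2,3-dimethyl-2-[2-(2-methyl-1,3-dioxolan-2-yl)ethyl]cyclohexan-1-one F4. With the side-chain carbonyl masked, triflation (KN(SiMe3)2, PhNTf2) should give (5R,6S)-5,6-dimethyl-6-[2-(2-methyl-1,3-dioxolan-2-yl)ethyl]cyclohex-1-en-1-yl trifluoromethanesulfonate F5, and Stille vinylation 2-{2-[(1S,6R)-2-ethenyl-1,6-dimethylcyclohex-2-en-1-yl]ethyl}-2-methyl-1,3-dioxolane F6. Hydrolysis with pyridinium tosylate in wet acetone frees 4-[(1S,6R)-2-ethenyl-1,6-dimethylcyclohex-2-en-1-yl]butan-2-one F7, which has no second carbonyl to attack and is olefinated with 6 and NaH to 10.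

Step 4. The most likely failure is competing removal of a γ-hydrogen of the conjugated ester, which would scramble the C13=C14 geometry or deconjugate it. Intramolecular conjugate addition of the ring enolate to that ester before triflation is a second concern, since both paths are open to a strong base. The fallback sets out from 7 and returns at 10 and uses no enolate. The vinylcerium reagent from CH2=CHMgBr and CeCl3 (THF, −78 °C) should add to the hindered ring ketone in preference to the ester and give ethyl (2E)-5-[(1S,6R)-2-ethenyl-2-hydroxy-1,6-dimethylcyclohexyl]-3-methylpent-2-enoate F8. Dehydration with the Burgess reagent, which within the ring can only remove a C5 hydrogen because C9 is quaternary, then gives 10.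

Step 2. The most likely failure is Lewis-acid oligomerisation of 4 and protodesilylation of 3 before the C–C bond forms. Incomplete face selectivity at the new quaternary centre is a lesser concern. The fallback sets out from 3 and returns at 5. MeLi converts 3 into the lithium enolate, which is alkylated with the reactive allylic halide 1,3-dichlorobut-2-ene to give (2S,3R)-2-(3-chlorobut-2-en-1-yl)-2,3-dimethylcyclohexan-1-one F9. Wichterle hydrolysis of the vinyl chloride (cold concentrated H2SO4, short contact) then unmasks the methyl ketone of 5.

Step 1. The most likely failure is incomplete O-silylation of the weakly nucleophilic aluminium enolate and hydrolysis of the labile tetrasubstituted enol ether during isolation. The fallback sets out from 1 and returns at 3. The conjugate addition is quenched with aqueous NH4Cl and (3R)-2,3-dimethylcyclohexan-1-one F10 is isolated as a mixture of C2 epimers. Silylation under equilibrating conditions (TMSCl, NaI, Et3N, MeCN) then regenerates the more substituted enol ether 3; the C2 centre is lost in this step, so the epimer mixture is of no consequence.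

## Further compounds

F1 | step 8 | ethyl ent-18-oxohalima-1(10),13E-dien-15-oate (ethyl (2E)-5-[(1S,2R,4aS,5S)-5-formyl-1,2,5-trimethyl-1,2,3,4,4a,5,6,7-octahydronaphthalen-1-yl]-3-methylpent-2-enoate) | CCOC(=O)/C=C(\C)CC[C@]1(C)C2=CCC[C@](C)(C=O)[C@H]2CC[C@H]1C
F2 | step 8 | ent-halima-1(10),13E-diene-15,18-dioic acid 15-ethyl ester | CCOC(=O)/C=C(\C)CC[C@]1(C)C2=CCC[C@](C)(C(=O)O)[C@H]2CC[C@H]1C
F3 | step 8 | 15-hydroxy-ent-halima-1(10),13E-dien-18-oic acid | OC/C=C(\C)CC[C@]1(C)C2=CCC[C@](C)(C(=O)O)[C@H]2CC[C@H]1C
F4 | step 3 | (2S,3R)-2,3-dimethyl-2-[2-(2-methyl-1,3-dioxolan-2-yl)ethyl]cyclohexan-1-one | CC1(CC[C@]2(C)C(=O)CCC[C@H]2C)OCCO1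
F5 | step 3 | (5R,6S)-5,6-dimethyl-6-[2-(2-methyl-1,3-dioxolan-2-yl)ethyl]cyclohex-1-en-1-yl trifluoromethanesulfonate | CC1(CC[C@]2(C)C(OS(=O)(=O)C(F)(F)F)=CCC[C@H]2C)OCCO1
F6 | step 3 | 2-{2-[(1S,6R)-2-ethenyl-1,6-dimethylcyclohex-2-en-1-yl]ethyl}-2-methyl-1,3-dioxolane | CC1(CC[C@]2(C)C(C=C)=CCC[C@H]2C)OCCO1
F7 | step 3 | 4-[(1S,6R)-2-ethenyl-1,6-dimethylcyclohex-2-en-1-yl]butan-2-one | CC(=O)CC[C@]1(C)C(C=C)=CCC[C@H]1C
F8 | step 4 | ethyl (2E)-5-[(1S,6R)-2-ethenyl-2-hydroxy-1,6-dimethylcyclohexyl]-3-methylpent-2-enoate (either configuration at the carbinol carbon) | CCOC(=O)/C=C(\C)CC[C@]1(C)C(O)(C=C)CCC[C@H]1C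
F9 | step 2 | (2S,3R)-2-(3-chlorobut-2-en-1-yl)-2,3-dimethylcyclohexan-1-one (E/Z mixture) | CC(Cl)=CC[C@]1(C)C(=O)CCC[C@H]1C
F10 | step 1 | (3R)-2,3-dimethylcyclohexan-1-one (mixture of C2 epimers) | CC1C(=O)CCC[C@H]1C
A1 | alternative 1 | methyl (2S,6E,10E)-12-[(tert-butyldimethylsilyl)oxy]-2,7,10-trimethyl-5-oxo-2-[(1E,3E)-penta-1,3-dien-1-yl]dodeca-6,10-dienoate | CC(C)(C)[Si](C)(C)OC/C=C(\C)CC/C(C)=C/C(=O)CC[C@](C)(C(=O)OC)/C=C/C=C/C
A2 | alternative 1 | methyl 15-[(tert-butyldimethylsilyl)oxy]-1-oxo-ent-halima-6,13E-dien-18-oate (cis ring fusion, H10 cis to H5) | CC(C)(C)[Si](C)(C)OC/C=C(\C)CC[C@]1(C)[C@H]2C(=O)CC[C@](C)(C(=O)OC)[C@H]2C=C[C@H]1C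
A3 | alternative 2 | methyl (1S,2R)-2-[(3R,4E)-6-[(tert-butyldimethylsilyl)oxy]-3,4-dimethylhex-4-en-1-yl]-1-methyl-3-(trifluoromethanesulfonyloxy)cyclohex-3-ene-1-carboxylate | CC(C)(C)[Si](C)(C)OC/C=C(\C)[C@H](C)CC[C@H]1C(OS(=O)(=O)C(F)(F)F)=CCC[C@]1(C)C(=O)OC
A4 | alternative 2 | methyl 12-oxo-13,14,15,16-tetranor-ent-halim-1(10)-en-18-oate | O=CC[C@]1(C)C2=CCC[C@](C)(C(=O)OC)[C@H]2CC[C@H]1C
A5 | alternative 3 | (2S)-2-{(1S,3S,4R)-3-[(3E)-5-[(tert-butyldimethylsilyl)oxy]-3-methylpent-3-en-1-yl]-3,4-dimethyl-2-methylidenecyclohexyl}-2-methylhex-5-enoic acid | CC(C)(C)[Si](C)(C)OC/C=C(\C)CC[C@]1(C)C(=C)[C@@H]([C@](C)(CCC=C)C(=O)O)CC[C@H]1C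
A6 | alternative 3 | 15-[(tert-butyldimethylsilyl)oxy]-ent-halima-1(10),13E-dien-18-oic acid | CC(C)(C)[Si](C)(C)OC/C=C(\C)CC[C@]1(C)C2=CCC[C@](C)(C(=O)O)[C@H]2CC[C@H]1C
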